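If the quick step G ⇌ D stands at its equilibrium (a rapid pre-equilibrium), D follows G by one ratio, and I set out to see how far that carries, writing amounts as fractions of the G charged.

common to all: G 1.0 M

| flask | remark | time |
|---|---|---|
| dusk | one stirred flow tank at steady state, fed with the mixture as stated, mean residence time 50.0 min |  |
| dawn | a single well-mixed tank run continuously and read at steady state, 10 min in it on average |  |
| autumn | everything together in a closed stirred flask, run for 10 min | 10 min |

    G ⇌ D (K1 = 0.40, k1 = 0.62 /min)
    G ⇌ Q (K2 = 0.48, k2 = 0.14 /min)
    D ⇌ X (K3 = 3.0, k3 = 0.13 /min)

- the set-up with the highest amount of D at the outlet or at the end, in percent of the G put in ("none" if the first two lie within 2 percentage points) (dusk / dawn / autumn / none)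
- amount of D at the outlet or at the end, in percent of the G put in, dusk
- amount of D at the outlet or at the end, in percent of the G put in, dawn
- amount of D at the outlet or at the end, in percent of the G put in, autumn

- the stated concentrations are those of everything mixed, before any reaction; amounts are the same in each set-up
- run time (autumn): 10 min

1. I began with the dawn tank. There the pair G and D relaxes at 2.17 /min, faster than the outlet and the step to X together take D away, at 0.230 /min, so I first put D at 0.40 of G.

2. In the dawn tank, what enters Q must leave by the outlet or the back step, which makes Q 0.357 of G, and the same balance makes X 0.907 of D. Adding the four to one charge gave G 0.472 and D 18.9 %.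

3. But I doubted this, since the drain on D in the dawn tank is 0.148 of the back step, which is too much to ignore, and D must lag below 0.40 of G. So I wrote the balance of D itself. It came to 0.356, and this tie ratio, the forward constant of G to D divided by the net loss constant of D through outlet, back step and X, replaced the first guess. The dawn tank then held G 0.491 and D 17.5 %.

4. For the dusk tank, with its mean stay of 50.0 min, Q became 0.449 of G and X 2.05 of D. The tie ratio rose to 0.385, but G fell to 0.381, so D came to 14.7 %, less than in the dawn tank.

5. The autumn flask has no outlet and is read at a moment, so this balance gives it no value. My reckoning stopped there, with the call between dawn and autumn open.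

6. The forecast gave 14.7 % for dusk, 17.5 % for dawn, 16.5 % for autumn and the call none, holding that “The two best set-ups, dawn and autumn, differ by only about one percentage point”.

7. The simulation gave 14.7 % for dusk, 17.5 % for dawn and 16.4 % for autumn, so the call was none: dawn led autumn by 1 percentage point, less than the margin of 2 points.

8. I then used the tie ratio, 0.356 in the dawn tank, on the same tank with the reverse step, D to G, left out. Its loss constant keeps just the outlet and the net drain to X, so the ratio rose to 3.25, and the same sum gave G 0.132 and D 43.0 %, where the simulated run reads 43.0 %. The reverse step thus holds D down in the dawn tank, taking it from 43.0 % to 17.5 %, a loss of 26 points.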